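**Assumption:** the target has no stereocentre and no stereogenic alkene. It is achiral, so the "single enantiomer" is the compound itself and no stereocontrol is needed.

## Retrosynthetic overview
1. Target 13 comes from fluoride-mediated global desilylation of tris-TBS dihydrochalcone 11, so no acid meets the o-prenylphenol.
2. Key disconnection is the C(=O)–CH2 bond: linear (anti-Markovnikov) Rh hydroacylation of styrene 7 with salicylaldehyde-type aldehyde 10 (new step).
3. Styrene 7 comes from Stille vinylation of aryl iodide 5, which comes from silylation of 4, which comes from o,o'-C-diprenylation of 4-iodophenol 1.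
4. Aldehyde 10 comes from selective bis-silylation of 2,4,6-trihydroxybenzaldehyde 8, leaving the chelated OH free as the directing group.
5. No ring is formed; both arene rings are purchased.

## Route

**Step 1**
Reactants: 1 4-iodophenol; 2 prenyl bromide (1-bromo-3-methylbut-2-ene, 2.5 equiv)
Product: 4 4-iodo-2,6-bis(3-methylbut-2-en-1-yl)phenol, via 4-iodo-2-prenylphenol 3 (not isolated)
Conditions: KOH (2.5 equiv), H2O, rt, vigorous stirring, 24 h; chromatography
Reagents that add atoms: prenyl bromide 2, CC(C)=CCBr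
Why: In water the phenoxide oxygen is strongly hydrogen-bonded, so the ambident anion is alkylated at the ortho carbons (phenoxide C-alkylation then rearomatisation, twice) with the para position blocked by iodine.

**Step 2**
Reactants: 4 4-iodo-2,6-bis(3-methylbut-2-en-1-yl)phenol
Product: 5 tert-butyl[4-iodo-2,6-bis(3-methylbut-2-en-1-yl)phenoxy]dimethylsilane
Conditions: TBSCl (1.5 equiv), imidazole (3 equiv), DMAP (cat.), DMF, 50 °C
Reagents that add atoms: tert-butyldimethylsilyl chloride, CC(C)(C)[Si](C)(C)Cl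
Why: Standard imidazole-promoted O-silylation of a 2,6-dialkylphenol gives a hindered, robust aryl silyl ether under non-acidic conditions that leave the prenyl groups untouched.

**Step 3**
Reactants: 5 tert-butyl[4-iodo-2,6-bis(3-methylbut-2-en-1-yl)phenoxy]dimethylsilane; 6 tributyl(vinyl)stannane (1.2 equiv)
Product: 7 tert-butyl[4-ethenyl-2,6-bis(3-methylbut-2-en-1-yl)phenoxy]dimethylsilane
Conditions: Pd(PPh3)4 (5 mol %), BHT (cat.), toluene, 100 °C
Reagents that add atoms: tributyl(vinyl)stannane 6, C=C[Sn](CCCC)(CCCC)CCCC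
Why: Stille vinylation of an unhindered aryl iodide runs under neutral conditions, so the aryl TBS ether and the trisubstituted alkenes survive, and BHT suppresses styrene polymerisation.

**Step 4**
Reactants: 8 2,4,6-trihydroxybenzaldehyde
Product: 10 2-hydroxy-4,6-bis(tert-butyldimethylsilyloxy)benzaldehyde, via 4-O-TBS-phloroglucinaldehyde 9 (not isolated)
Conditions: TBSCl (2.1 equiv), imidazole (4.5 equiv), CH2Cl2/DMF (10:1), 0 °C
Reagents that add atoms: tert-butyldimethylsilyl chloride, CC(C)(C)[Si](C)(C)Cl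
Why: Selective O-silylation takes the most acidic 4-OH first and then one ortho OH, after which the last OH is locked in a hydrogen bond to the formyl oxygen and is deactivated.

**Step 5 (key step)**
Reactants: 10 2-hydroxy-4,6-bis(tert-butyldimethylsilyloxy)benzaldehyde (1.0 equiv); 7 tert-butyl[4-ethenyl-2,6-bis(3-methylbut-2-en-1-yl)phenoxy]dimethylsilane (1.5 equiv)
Product: 11 1-[2-hydroxy-4,6-bis(tert-butyldimethylsilyloxy)phenyl]-3-[4-(tert-butyldimethylsilyloxy)-3,5-bis(3-methylbut-2-en-1-yl)phenyl]propan-1-one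
Conditions: [Rh(cod)OMe]2 (2.5 mol %), bis(dicyclohexylphosphino)methane (dcpm, 5.5 mol %), BHT (5 mol %), 2-MeTHF, 60 °C, Ar
Reagents that add atoms: none
Why: Proposed new method: Rh–OMe deprotonates the free phenol of 10 and the κO-phenoxide directs formyl C–H oxidative addition to a five-membered acyl–Rh(III)–H chelate that resists decarbonylation; only the monosubstituted vinyl group of 7 can bind (the trisubstituted prenyl alkenes are too hindered), hydrometalation is reversible, and turnover-limiting C–C reductive elimination from the secondary η3-benzyl isomer onto a 2,6-disubstituted aroyl group inside the small-bite-angle dcpm pocket is sterically prohibitive, so the primary alkyl isomer is drained (Curtin–Hammett) to the linear ketone; the closest known reaction type is Rh-catalysed linear hydroacylation of unactivated α-olefins with salicylaldehydes, together with small-bite-angle Rh diphosphine hydroacylation with chelating aldehydes, and what is new is linear selectivity on a vinylarene (normally branched-selective) with a 6-substituted salicylaldehyde in a triene substrate.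

**Step 6**
Reactants: 11 tris-TBS dihydrochalcone
Product: 13 4,2',4',6'-tetrahydroxy-3,5-diprenyldihydrochalcone, via 4-O-TBS dihydrochalcone 12 (not isolated)
Conditions: TBAF (3.5 equiv), AcOH (3.5 equiv), THF, 0 °C to rt, Ar; pH 6 buffer work-up
Reagents that add atoms: none
Why: Fluoride desilylation buffered with AcOH removes the activated A-ring silyl ethers first and the hindered B-ring one last, with no Brønsted acid strong enough to cyclise the o-prenylphenol to a chroman and no free base to oxidise the acylphloroglucinol.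

## Compound list
1 | 4-iodophenol | Oc1ccc(I)cc1 | starting material
2 | prenyl bromide (1-bromo-3-methylbut-2-ene) | CC(C)=CCBr | starting material
3 | 4-iodo-2-(3-methylbut-2-en-1-yl)phenol | CC(C)=CCc1cc(I)ccc1O | intermediate (not isolated)
4 | 4-iodo-2,6-bis(3-methylbut-2-en-1-yl)phenol | CC(C)=CCc1cc(I)cc(CC=C(C)C)c1O | intermediate
5 | tert-butyl[4-iodo-2,6-bis(3-methylbut-2-en-1-yl)phenoxy]dimethylsilane | CC(C)=CCc1cc(I)cc(CC=C(C)C)c1O[Si](C)(C)C(C)(C)C | intermediate
6 | tributyl(vinyl)stannane | C=C[Sn](CCCC)(CCCC)CCCC | starting material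
7 | tert-butyl[4-ethenyl-2,6-bis(3-methylbut-2-en-1-yl)phenoxy]dimethylsilane | C=Cc1cc(CC=C(C)C)c(O[Si](C)(C)C(C)(C)C)c(CC=C(C)C)c1 | intermediate
8 | 2,4,6-trihydroxybenzaldehyde | O=Cc1c(O)cc(O)cc1O | starting material
9 | 4-(tert-butyldimethylsilyloxy)-2,6-dihydroxybenzaldehyde | O=Cc1c(O)cc(O[Si](C)(C)C(C)(C)C)cc1O | intermediate (not isolated)
10 | 2-hydroxy-4,6-bis(tert-butyldimethylsilyloxy)benzaldehyde | O=Cc1c(O)cc(O[Si](C)(C)C(C)(C)C)cc1O[Si](C)(C)C(C)(C)C | intermediate
11 | 1-[2-hydroxy-4,6-bis(TBSO)phenyl]-3-[4-(TBSO)-3,5-diprenylphenyl]propan-1-one | CC(C)=CCc1cc(CCC(=O)c2c(O)cc(O[Si](C)(C)C(C)(C)C)cc2O[Si](C)(C)C(C)(C)C)cc(CC=C(C)C)c1O[Si](C)(C)C(C)(C)C | intermediate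
12 | 3-[4-(TBSO)-3,5-diprenylphenyl]-1-(2,4,6-trihydroxyphenyl)propan-1-one | CC(C)=CCc1cc(CCC(=O)c2c(O)cc(O)cc2O)cc(CC=C(C)C)c1O[Si](C)(C)C(C)(C)C | intermediate (not isolated)
13 | 4,2',4',6'-tetrahydroxy-3,5-diprenyldihydrochalcone (achiral) | CC(C)=CCc1cc(CCC(=O)c2c(O)cc(O)cc2O)cc(CC=C(C)C)c1O | target

## Summary
Total step count: 6.
Longest linear sequence: 5 (steps 1, 2, 3, 5, 6); step 4 is the convergent branch.

## Three steps most likely to fail

**Step 5 (proposed new hydroacylation).**
- Risks: branched ketone formation, slow turnover with the 6-silyloxy aldehyde, and Rh–H isomerisation of the prenyl groups.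
- The fallback uses known chemistry. It sets out from 5 and comes back to the route at 13.
- Iodide 5 undergoes I/Li exchange (n-BuLi, THF, −78 °C) and formylation with DMF to give 4-(tert-butyldimethylsilyloxy)-3,5-diprenylbenzaldehyde F1.
- Commercial 2',4',6'-trihydroxyacetophenone is persilylated (TBSOTf, 2,6-lutidine, CH2Cl2) to 2',4',6'-tris(tert-butyldimethylsilyloxy)acetophenone F2.
- The lithium enolate of F2 (LDA, THF, −78 °C) adds to F1 to give the racemic β-hydroxy ketone F3.
- MsCl/Et3N eliminates F3 to the (E)-tetra-TBS chalcone F4.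
- Copper hydride conjugate reduction (Stryker's reagent, toluene, rt) saturates only the enone and gives the tetra-TBS dihydrochalcone F5.
- TBAF/AcOH, as in step 6, then delivers 13.

**Step 1 (aqueous o,o'-diprenylation).**
- Risks: O-prenylation, incomplete second alkylation, and a moderate yield.
- The fallback sets out from 1, passes through 3 and comes back at 4. It uses iterative aromatic Claisen rearrangement in place of direct C-alkylation.
- Phenol 1 is etherified with 3-chloro-3-methylbut-1-yne (CuCl2 cat., DBU, MeCN, 0 °C) to 1-iodo-4-[(2-methylbut-3-yn-2-yl)oxy]benzene F6.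
- Semihydrogenation (Lindlar catalyst, quinoline, H2) gives 1-iodo-4-[(2-methylbut-3-en-2-yl)oxy]benzene F7.
- Heating (PhNEt2, 130 °C) gives 3 by [3,3] shift.
- The same three operations on 3 give the 1,1-dimethylpropargyl ether of 3 F8, then the 1,1-dimethylallyl ether of 3 F9, and then 4.

**Step 4 (selective bis-silylation).**
- Risks: mono/bis/tris mixtures, and a bulky OTBS group next to the formyl group.
- The fallback sets out from 8 and comes back at 12. It switches the A ring to an acetal protecting-group strategy.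
- Aldehyde 8 with MOMCl (2.1 equiv) and DIPEA in CH2Cl2 at 0 °C gives 2-hydroxy-4,6-bis(methoxymethoxy)benzaldehyde F10.
- F10 is coupled with 7 under the step 5 conditions to give the bis-MOM mono-TBS dihydrochalcone F11.
- Dilute HCl in MeOH (rt to 40 °C) removes the MOM groups while the B-ring phenol is still silylated, so chroman formation is impossible. This gives 12.
- Compound 12 is desilylated as in step 6.

## Further compounds
F1 | step 5 | 4-(tert-butyldimethylsilyloxy)-3,5-bis(3-methylbut-2-en-1-yl)benzaldehyde | O=Cc1cc(CC=C(C)C)c(O[Si](C)(C)C(C)(C)C)c(CC=C(C)C)c1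
F2 | step 5 | 2',4',6'-tris(tert-butyldimethylsilyloxy)acetophenone | CC(=O)c1c(O[Si](C)(C)C(C)(C)C)cc(O[Si](C)(C)C(C)(C)C)cc1O[Si](C)(C)C(C)(C)C
F3 | step 5 | racemic 3-hydroxy-3-[4-(TBSO)-3,5-diprenylphenyl]-1-[2,4,6-tris(TBSO)phenyl]propan-1-one | CC(C)=CCc1cc(C(O)CC(=O)c2c(O[Si](C)(C)C(C)(C)C)cc(O[Si](C)(C)C(C)(C)C)cc2O[Si](C)(C)C(C)(C)C)cc(CC=C(C)C)c1O[Si](C)(C)C(C)(C)C
F4 | step 5 | (E)-3-[4-(TBSO)-3,5-diprenylphenyl]-1-[2,4,6-tris(TBSO)phenyl]prop-2-en-1-one | CC(C)=CCc1cc(/C=C/C(=O)c2c(O[Si](C)(C)C(C)(C)C)cc(O[Si](C)(C)C(C)(C)C)cc2O[Si](C)(C)C(C)(C)C)cc(CC=C(C)C)c1O[Si](C)(C)C(C)(C)C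
F5 | step 5 | 3-[4-(TBSO)-3,5-diprenylphenyl]-1-[2,4,6-tris(TBSO)phenyl]propan-1-one | CC(C)=CCc1cc(CCC(=O)c2c(O[Si](C)(C)C(C)(C)C)cc(O[Si](C)(C)C(C)(C)C)cc2O[Si](C)(C)C(C)(C)C)cc(CC=C(C)C)c1O[Si](C)(C)C(C)(C)C
F6 | step 1 | 1-iodo-4-[(2-methylbut-3-yn-2-yl)oxy]benzene | C#CC(C)(C)Oc1ccc(I)cc1
F7 | step 1 | 1-iodo-4-[(2-methylbut-3-en-2-yl)oxy]benzene | C=CC(C)(C)Oc1ccc(I)cc1
F8 | step 1 | 4-iodo-2-(3-methylbut-2-en-1-yl)-1-[(2-methylbut-3-yn-2-yl)oxy]benzene | C#CC(C)(C)Oc1ccc(I)cc1CC=C(C)C
F9 | step 1 | 4-iodo-2-(3-methylbut-2-en-1-yl)-1-[(2-methylbut-3-en-2-yl)oxy]benzene | C=CC(C)(C)Oc1ccc(I)cc1CC=C(C)C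
F10 | step 4 | 2-hydroxy-4,6-bis(methoxymethoxy)benzaldehyde | COCOc1cc(O)c(C=O)c(OCOC)c1
F11 | step 4 | 1-[2-hydroxy-4,6-bis(methoxymethoxy)phenyl]-3-[4-(TBSO)-3,5-diprenylphenyl]propan-1-one | CC(C)=CCc1cc(CCC(=O)c2c(O)cc(OCOC)cc2OCOC)cc(CC=C(C)C)c1O[Si](C)(C)C(C)(C)C
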